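At early times the violet run still moves: substrate falls from 64% at 8.00 min to 54% at 20.0 min, then stands near 46%. The teal flask shows no fall of substrate after its first reading at 0.500 h. The means of its readings are substrate 35.5% and target 58.0%.

in all of them: substrate 20 mM

|  | free enzyme | temperature | remark | time |
|---|---|---|---|---|
| teal | 10 µM | 37 °C | the very flask that is asked about, followed so far |  |
| violet | 5 µM | 32 °C | run made earlier |  |
| flask | 10 µM | 37 °C |  | 8.0 h |

teal run (percent of the substrate charged)

| time / h | target / % | substrate / % |
|---|---|---|
| 0.500 | 59 | 32 |
| 1.50 | 57 | 34 |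
| 3.00 | 57 | 35 |
| 4.00 | 56 | 37 |
| 6.00 | 60 | 36 |
| 8.00 | 59 | 39 |

violet run (percent of the substrate charged)

| time / min | target / % | substrate / % |
|---|---|---|
| 8.00 | 34 | 64 |
| 12.0 | 41 | 59 |
| 20.0 | 48 | 54 |
| 30.0 | 46 | 47 |
| 50.0 | 49 | 47 |
| 90.0 | 46 | 46 |

(scatter of a reading: 2 percentage points)

- spring: at 8.0 h add free enzyme, 50.0% of the amount charged, then wait 4.0 h
- noon: change nothing and wait 4.0 h more
- dusk: at 8.0 h raise the temperature by 20 K, then wait 4.0 h
- winter: at 8.0 h take out 90% of the target then present, then wait 4.0 h

- target taken out counts as made
- what was read earlier has a scatter of 2 percentage points, one standard deviation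
- additions bring no volume worth counting

1. target, in percent of the substrate first charged, at 8.0 h
2. which option adds most target ("none" when 2 percentage points or less is all one gets) (spring / noon / dusk / winter / none)
3. target present, with what was taken out counted in, in percent of the substrate first charged, after noon
4. target present, with what was taken out counted in, in percent of the substrate first charged, after dusk

Both runs stop with substrate on hand, so I count turnovers. I assume the enzyme works first order in substrate (pseudo-first-order) until it dies. Then the logarithm of the depletion counts what a charge delivers. Teal gives 0.104 µM⁻¹ for ρ, the reach: −ln S over E, with S the substrate fraction left at the stop and E the enzyme charged, at fixed temperature. Violet reads 0.152 µM⁻¹ at 32 °C, more than teal, which suits an enzyme living longer when colder.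

With dead enzyme I expect noon, dusk and winter to add nothing, and target to stay near 58.0%. Spring buys more reach at the same temperature, so I reckon teal substrate falls to 21.2%. The teal means read target as 89.9% of the substrate used, so I expect a gain of 13 percentage points, more than the margin.

The weak link is that the stop might be an equilibrium. Then target over substrate climbs from 1.01 at 32 °C to 1.63 at 37 °C. That is steep for so small a step, so I commit to death.

The forecast says 58% (56% to 60%), 58% after noon, 59% after dusk (up to 82%), and picks spring, with a gain near 14 points: “I lean towards death, though not firmly”.

The flask gives 57.0%, 57.0% after noon and 57.0% after dusk. The best option is spring, at 8.1 points, less than my gain.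

    free enzyme → unfolded enzyme (k = 0.0150 min⁻¹, Ea = 240 kJ mol⁻¹)
    substrate + free enzyme → target + free enzyme, rate k2*[substrate]*[free enzyme]/(1 + ([substrate]/Km2)) (0.0630 M, k = 30000 L mol⁻¹ min⁻¹, Ea = 40.0 kJ mol⁻¹)
    free enzyme → spent catalyst (k = 0.220 min⁻¹, Ea = 94.0 kJ mol⁻¹)
    target + free enzyme ⇌ isomer of the product + free enzyme, rate k4*[free enzyme]*[target] forward; the back reaction follows from the equilibrium constant (K = 1.70, k = 6200 L mol⁻¹ min⁻¹, Ea = 42.0 kJ mol⁻¹, ΔH = −42.0 kJ mol⁻¹)
    (constants at 37 °C)

The slowest mode of this flask, as it stands at 8.00 h, has a half-life of 2.95 min, far shorter than the 8.0 h waited. The share of catalyst that can still turn over is 0% at 8.00 h. For a neighbour flask charged with 2.50 µM, a quarter of this enzyme at the same temperature, ρ gives an estimate of substrate 77.1%. Computed, it holds substrate 77.9% and target 21.3%.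

The earlier runs and the new flask are simulated from invented constants; noise was put on by code.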